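At early times the gamma and theta runs told me little, the target at 3.00 min standing at 2.1% and 3.1% against a scatter of 1 percentage point, so I reckoned from their last readings.

| flask | substrate | gas | remark | time |
|---|---|---|---|---|
| gamma | 0.12 M | 83 mM (held) | run made earlier |  |
| theta | 0.17 M | 83 mM (held) | run made earlier |  |
| flask | 0.23 M | 83 mM (held) |  | 12 min |

| run | time / min | target / % | substrate / % |
|---|---|---|---|
| gamma | 1.00 | 1.5 | 98.9 |
| gamma | 3.00 | 2.1 | 95.0 |
| gamma | 6.00 | 7.1 | 86.3 |
| gamma | 8.00 | 9.3 | 80.7 |
| gamma | 12.0 | 14.5 | 71.0 |
| theta | 1.00 | 1.5 | 99.2 |
| theta | 2.00 | 0.9 | 97.1 |
| theta | 3.00 | 3.1 | 95.6 |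
| theta | 6.00 | 6.3 | 86.7 |
| theta | 12.0 | 14.2 | 70.6 |

(readings scatter by 1 percentage point)

- at the start none of coupling partner is dissolved
- steps under discussion: coupling partner + loose pair -> isomer of the product; tight pair <-> loose pair; substrate <-> tight pair; coupling partner + tight pair -> target; gas <-> coupling partner

* the target standing at 12 min, as a percentage of the substrate charged
* concentration of coupling partner in solution at 12 min, in percent of saturation

I assumed that what leaves the substrate arrives as target or isomer of the product, with the pairs as fast steps in between. The end readings gave 0.0288 /min as the fractional loss rate, the part of the standing substrate lost per minute, a pseudo-first-order constant. They also gave 49.1% of the loss as target.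

I took time first: by hand, the flask at 12 min would hold 14.3% target. Then I took the charge: by hand it would change no percentage while the partner kept up, and from 0.12 M to 0.17 M the target went from 14.5% to 14.2%, inside the scatter. So I committed to 14.3%. The gas stood at 83 mM in every run. Each substrate lost takes one partner, so the demand as a fraction of the charge is the loss rate times the substrate standing, but I drew no transfer speed from the readings, and I put no number on the partner.

The forecast said 14.1% and 92%, a target slightly below mine, holding that “the dissolved partner is probably near saturation”.

The flask gave 13.4% and 75.5%.

    coupling partner + loose pair → isomer of the product (k = 97.0 /M/s)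
    tight pair ⇌ loose pair (K = 0.430, k = 13.0 /s)
    substrate ⇌ tight pair (K = 2.70 × 10⁻⁴, k = 0.00100 /s)
    coupling partner + tight pair → target (k = 33.0 /M/s)
    gas ⇌ coupling partner, rate k5*(csat - [coupling partner]) (kL = 0.00500 /s)

The target of the forecast stood within tolerance; its partner stood 17 points too high. In the flask the gas transfer did half of its turnover up to 12 min by 3.90 min, and the partner stood at 65.0% of saturation at 6.00 min and at 75.5% at 12 min. Meanwhile the substrate fed the tight pair, which stood at 0.00907% at 12.0 min, and net turnover carried 13.4% on to target and 14.5% to loose pair. At 12 min in the flask my reckoned loss rate asked 0.0207 /min of the charge, and transfer brought 0.0266 /min. For the neighbouring flask, the same charge read at 20 min, 0.0288 /min leaves 56.2% substrate and 21.5% target; that flask gave 55.5% and 21.4%.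

The readings come from a simulation on assumed constants; scatter was added.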